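**Plan**

- Target: (3R,5R)-5-hydroxy-1,7-bis(4-hydroxyphenyl)heptan-3-yl acetate. Without the acetyl group it is C2-symmetric, and its only rings are the two identical 4-hydroxyphenyl rings on C1 and C7.
- Enabling feature: O–C3–C4–C5–O is a propane-1,3-diol unit whose carbinol carbons C3 and C5 each carry one carbon substituent (C2, C6) with the same R configuration.
- Cuts, in retrosynthetic order: the acetate C–O and two O-benzyl groups; then C1–C2 and C6–C7 as styrenyl C=C bonds (cross-metathesis on propenyl ends obtained from allyl by a one-carbon alkene shift); then C2–C3 and C5–C6 (double allylation of propane-1,3-diol).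
- Forward: no ring of the target is built. The C3 diol is extended at both ends at once, masked as the trans-acetonide, taken allyl → propenyl → 4-benzyloxystyryl, saturated, unmasked, mono-acetylated through its cyclic orthoacetate and debenzylated.
- Stereochemistry: C3 and C5 are both set by the chiral iridium catalyst in step 1 and not touched afterwards. C2 symmetry makes the two hydroxyls equivalent, so mono-acetylation needs no site selection.

Key step: step 1

Assumption: the (R)-enantiomer of Cl,MeO-BIPHEP is taken to deliver the (4R,6R)-diol. The sense is to be confirmed on compound 6 (optical rotation, Mosher esters), and the antipodal ligand used if it proves opposite, with nothing else changed.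

**Route**

Step 1
Reactants: 1 propane-1,3-diol; 2 allyl acetate
Product: 6 (4R,6R)-nona-1,8-diene-4,6-diol, via 3-hydroxypropanal 3 (not isolated), via (3R)-hex-5-ene-1,3-diol 4 (not isolated), via (3R)-3-hydroxyhex-5-enal 5 (not isolated)
Conditions: [Ir(cod)Cl]2 (5 mol%), (R)-Cl,MeO-BIPHEP (10 mol%), 4-Cl-3-NO2-C6H3CO2H (20 mol%), Cs2CO3 (40 mol%), 2 (10 equiv), 1,4-dioxane, 90 °C, sealed vessel
Reagents that add atoms: none
Why: The ortho-cyclometallated π-allyl iridium(III) C,O-benzoate formed in situ exchanges with a primary alkoxide of 1, β-hydride elimination gives aldehyde 3 and an iridium hydride, deprotonation and oxidative addition of 2 regenerate the allyl complex, and its σ-allyl form adds to the bound aldehyde through a closed six-membered chair transition state; the same cycle at the other terminus (4 to 5 to 6) completes the two-directional extension. This is the iridium-catalysed transfer-hydrogenative carbonyl allylation from the alcohol oxidation level (Krische allylation), known for 1,3-diols and allyl acetate in this double mode. No ring is closed. Both new stereocentres (C4 and C6 of 6) are fixed by the chiral bisphosphine on iridium, which selects the aldehyde face in each addition independently of the carbinol already present, so mono-adduct of the wrong hand is drained into the separable meso diol and the C2-symmetric anti diol is enantiomerically enriched (Horeau-type amplification). The step needs C- rather than O-allylation and reaction at primary carbinols only; the nitrobenzoate-modified catalyst with carbonate base should secure the first, and the slow dehydrogenation of the secondary homoallylic alcohols together with immediate capture of each transient β-hydroxy aldehyde should secure the second.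

Step 2
Reactants: 6 (4R,6R)-nona-1,8-diene-4,6-diol
Product: 7 (4R,6R)-2,2-dimethyl-4,6-di(prop-2-en-1-yl)-1,3-dioxane
Conditions: Me2C(OMe)2, PPTS (cat.), CH2Cl2, rt
Reagents that add atoms: 2,2-dimethoxypropane, COC(C)(C)OC
Why: Acid-catalysed transketalisation (acetonide formation) protects the anti-1,3-diol and, as a trans-4,6-disubstituted dioxane, holds the two side chains on opposite ring faces so that ring-closing metathesis cannot compete in step 4.

Step 3
Reactants: 7 (4R,6R)-2,2-dimethyl-4,6-di(prop-2-en-1-yl)-1,3-dioxane
Product: 8 (4S,6S)-2,2-dimethyl-4,6-di[(1E)-prop-1-en-1-yl]-1,3-dioxane (same spatial arrangement as 7; the descriptors change only because the alkenyl carbon now outranks ring C5)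
Conditions: Pd(dba)2 (2 mol%), P(t-Bu)3 (2 mol%), i-PrCOCl (2 mol%), toluene, 80 °C
Reagents that add atoms: none
Why: A Pd–H species generated in situ adds to each terminal alkene and β-hydride eliminates toward the internal position (alkene isomerisation by hydrometallation/β-hydride elimination, one-carbon chain walk); the 1,2-disubstituted alkene re-inserts much more slowly and a second shift would have to build a trisubstituted enol ether at the ring carbon, so migration should stop at propenyl, and the E/Z ratio is immaterial because the methyl-bearing carbon is excised in step 4 and the alkene is saturated in step 5.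

Step 4
Reactants: 8 (4S,6S)-2,2-dimethyl-4,6-di[(1E)-prop-1-en-1-yl]-1,3-dioxane; 9 1-(benzyloxy)-4-ethenylbenzene
Product: 10 (4S,6S)-4,6-bis{(E)-2-[4-(benzyloxy)phenyl]ethenyl}-2,2-dimethyl-1,3-dioxane
Conditions: Hoveyda–Grubbs II (2 × 5 mol%), 9 (6 equiv), CH2Cl2, 40 °C, argon sparge
Reagents that add atoms: none
Why: Olefin cross-metathesis exchanges the ethylidene end of each propenyl group for an arylmethylidene from the excess styrene with loss of volatile propene, the thermodynamically preferred E-styrenes should result, and the trans disposition of the two alkenyl groups on the dioxane makes ring closure to a bridged cyclopentene geometrically impossible.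

Step 5
Reactants: 10 (4S,6S)-4,6-bis{(E)-2-[4-(benzyloxy)phenyl]ethenyl}-2,2-dimethyl-1,3-dioxane
Product: 11 (4R,6R)-4,6-bis{2-[4-(benzyloxy)phenyl]ethyl}-2,2-dimethyl-1,3-dioxane
Conditions: TsNHNH2 (excess, in portions), NaOAc, DME/H2O, reflux
Reagents that add atoms: none
Why: Diimide reduction: HN=NH released from the sulfonyl hydrazide delivers H2 to each C=C through a concerted cyclic transition state, and with no metal surface present neither the benzyl ethers nor the allylic C–O bonds of the dioxane can be hydrogenolysed; no stereocentre is created and C4/C6 are untouched.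

Step 6
Reactants: 11 (4R,6R)-4,6-bis{2-[4-(benzyloxy)phenyl]ethyl}-2,2-dimethyl-1,3-dioxane
Product: 12 (3R,5R)-1,7-bis[4-(benzyloxy)phenyl]heptane-3,5-diol
Conditions: AcOH/THF/H2O (3:1:1), 45 °C
Reagents that add atoms: none
Why: Acid-catalysed acetal hydrolysis cleaves the strained trans-acetonide at the ketal carbon only, so the carbinol C–O bonds and their configuration are retained and the aryl benzyl ethers are inert.

Step 7
Reactants: 12 (3R,5R)-1,7-bis[4-(benzyloxy)phenyl]heptane-3,5-diol
Product: 14 (3R,5R)-1,7-bis[4-(benzyloxy)phenyl]-5-hydroxyheptan-3-yl acetate, via cyclic methyl orthoacetate 13 (not isolated)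
Conditions: MeC(OMe)3 (1.5 equiv), PPTS (cat.), CH2Cl2, rt; then 80% aq. AcOH, rt
Reagents that add atoms: trimethyl orthoacetate, CC(OC)(OC)OC; water, O
Why: Acid-catalysed orthoester exchange closes the six-membered cyclic orthoacetate 13 on the 1,3-diol, and mild aqueous acid opens the derived dioxanylium ion through the hemi-orthoester to exactly one acetate and one free hydroxyl (mono-acylation of a diol via its cyclic orthoester); because the diol is C2-symmetric both modes of opening give the same compound and a diacetate cannot form.

Step 8
Reactants: 14 (3R,5R)-1,7-bis[4-(benzyloxy)phenyl]-5-hydroxyheptan-3-yl acetate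
Product: 15 (3R,5R)-5-hydroxy-1,7-bis(4-hydroxyphenyl)heptan-3-yl acetate
Conditions: H2 (1 atm), 10% Pd/C, EtOAc, rt
Reagents that add atoms: none
Why: Catalytic hydrogenolysis of the two aryl benzyl ethers in a neutral, non-nucleophilic solvent leaves the secondary acetate in place, and any 1,3-acyl migration would be degenerate in this C2-symmetric diol.

**Compound list**

1 | propane-1,3-diol | OCCCO | starting material
2 | allyl acetate (prop-2-en-1-yl acetate) | C=CCOC(C)=O | starting material
3 | 3-hydroxypropanal | O=CCCO | intermediate (not isolated)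
4 | (3R)-hex-5-ene-1,3-diol | OCC[C@H](O)CC=C | intermediate (not isolated)
5 | (3R)-3-hydroxyhex-5-enal | O=CC[C@H](O)CC=C | intermediate (not isolated)
6 | (4R,6R)-nona-1,8-diene-4,6-diol | O[C@H](CC=C)C[C@H](O)CC=C | intermediate
7 | (4R,6R)-2,2-dimethyl-4,6-di(prop-2-en-1-yl)-1,3-dioxane | CC1(C)O[C@H](CC=C)C[C@H](O1)CC=C | intermediate
8 | (4S,6S)-2,2-dimethyl-4,6-di[(1E)-prop-1-en-1-yl]-1,3-dioxane | CC1(C)O[C@H](/C=C/C)C[C@H](O1)/C=C/C | intermediate
9 | 1-(benzyloxy)-4-ethenylbenzene | C=Cc1ccc(OCc2ccccc2)cc1 | starting material
10 | (4S,6S)-4,6-bis{(E)-2-[4-(benzyloxy)phenyl]ethenyl}-2,2-dimethyl-1,3-dioxane | CC1(C)O[C@H](/C=C/c2ccc(OCc3ccccc3)cc2)C[C@H](O1)/C=C/c1ccc(OCc2ccccc2)cc1 | intermediate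
11 | (4R,6R)-4,6-bis{2-[4-(benzyloxy)phenyl]ethyl}-2,2-dimethyl-1,3-dioxane | CC1(C)O[C@H](CCc2ccc(OCc3ccccc3)cc2)C[C@H](O1)CCc1ccc(OCc2ccccc2)cc1 | intermediate
12 | (3R,5R)-1,7-bis[4-(benzyloxy)phenyl]heptane-3,5-diol | O[C@H](CCc1ccc(OCc2ccccc2)cc1)C[C@H](O)CCc1ccc(OCc2ccccc2)cc1 | intermediate
13 | (4R,6R)-4,6-bis{2-[4-(benzyloxy)phenyl]ethyl}-2-methoxy-2-methyl-1,3-dioxane | COC1(C)O[C@H](CCc2ccc(OCc3ccccc3)cc2)C[C@H](O1)CCc1ccc(OCc2ccccc2)cc1 | intermediate (not isolated)
14 | (3R,5R)-1,7-bis[4-(benzyloxy)phenyl]-5-hydroxyheptan-3-yl acetate | CC(=O)O[C@H](CCc1ccc(OCc2ccccc2)cc1)C[C@H](O)CCc1ccc(OCc2ccccc2)cc1 | intermediate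
15 | (3R,5R)-5-hydroxy-1,7-bis(4-hydroxyphenyl)heptan-3-yl acetate (CNP0132544.1) | CC(=O)O[C@H](CCc1ccc(O)cc1)C[C@H](O)CCc1ccc(O)cc1 | target

**Step count**

Total steps: 8. Longest linear sequence: 8 steps (1 and 2 to 15; compound 9 is purchased).

**Steps most likely to fail**

1. Step 3 (allyl to propenyl). The alkene may walk past the propenyl position toward the ring carbon, which would erode the C4/C6 configuration, or the two termini may isomerise to different extents and give mixtures that cannot be separated. The fallback sets out from 7 and returns at 11, bypassing steps 3–5 and attaching the aryl rings by sp3–sp2 coupling instead of metathesis. Ozonolysis of both allyl groups with borohydride work-up (O3, CH2Cl2/MeOH, −78 °C; then NaBH4) should give the diol 2,2'-[(4R,6R)-2,2-dimethyl-1,3-dioxane-4,6-diyl]di(ethan-1-ol) F1. Appel iodination (I2, PPh3, imidazole, CH2Cl2) should then give the diiodide (4S,6S)-4,6-bis(2-iodoethyl)-2,2-dimethyl-1,3-dioxane F2 (descriptor change formal only). Iron-catalysed alkyl–aryl Kumada coupling with commercial 4-(benzyloxy)phenylmagnesium bromide (FeCl3 cat., TMEDA, THF, 0 °C, slow addition) should deliver 11.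

2. Step 4 (double cross-metathesis). The styrene may be consumed by homodimerisation to a poorly reactive stilbene, exchange may stall after one terminus, or the catalyst may die on the hindered, allylically oxygenated internal alkenes. The fallback sets out from 8 and returns at 10, replacing metathesis by carbonyl olefination. Ozonolysis (O3, CH2Cl2, −78 °C; then Me2S) should give the dialdehyde (4S,6S)-2,2-dimethyl-1,3-dioxane-4,6-dicarbaldehyde F3, used crude. Twofold Horner–Wadsworth–Emmons olefination with the potassium anion (KHMDS, THF, −78 °C to rt) of diethyl {[4-(benzyloxy)phenyl]methyl}phosphonate F4 should give the E,E-bis-styrene 10. F4 is made by Arbuzov reaction of commercial 4-(benzyloxy)benzyl chloride with triethyl phosphite. The aldehyde is added to the pre-formed anion at low temperature to limit α-epimerisation.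

3. Step 5 (diimide reduction). Diimide may disproportionate faster than it reduces the second hindered, conjugated alkene, so hydrogen transfer stays incomplete despite repeated reagent charges. The fallback sets out from 10 and returns at 11, accepting loss of the phenol protection and restoring it. Heterogeneous hydrogenation (H2, Pd/C, EtOAc, rt, run to full debenzylation) should saturate both alkenes and cleave both benzyl ethers to give the bisphenol 4,4'-{[(4R,6R)-2,2-dimethyl-1,3-dioxane-4,6-diyl]di(ethane-2,1-diyl)}diphenol F5. Re-benzylation (BnBr, K2CO3, acetone, reflux) should then give 11.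

**Further compounds**

F1 | step 3 | 2,2'-[(4R,6R)-2,2-dimethyl-1,3-dioxane-4,6-diyl]di(ethan-1-ol) | CC1(C)O[C@H](CCO)C[C@H](O1)CCO
F2 | step 3 | (4S,6S)-4,6-bis(2-iodoethyl)-2,2-dimethyl-1,3-dioxane | CC1(C)O[C@H](CCI)C[C@H](O1)CCI
F3 | step 4 | (4S,6S)-2,2-dimethyl-1,3-dioxane-4,6-dicarbaldehyde | CC1(C)O[C@H](C=O)C[C@H](O1)C=O
F4 | step 4 | diethyl {[4-(benzyloxy)phenyl]methyl}phosphonate | CCOP(=O)(OCC)Cc1ccc(OCc2ccccc2)cc1
F5 | step 5 | 4,4'-{[(4R,6R)-2,2-dimethyl-1,3-dioxane-4,6-diyl]di(ethane-2,1-diyl)}diphenol | CC1(C)O[C@H](CCc2ccc(O)cc2)C[C@H](O1)CCc1ccc(O)cc1
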